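**Retrosynthetic overview**

1. Cembrane numbering is used: C1 carries the isopropylidene carbon C15, C2 and C9 are the ketones, C3–C4 the epoxide, C8 and C12 the methyl-bearing stereocentres, C13 and C14 the remaining ring CH2 groups next to C12.
2. The last C–C bond is C12–C13. It is made by ring closure of an acyclic keto-enyne: hydroboration, boron–zinc exchange and titanium-catalysed enantioselective dienyl transfer to the C12 methyl ketone. This closes the 14-membered ring and sets the C12 carbinol at once; C13=C14 is then hydrogenated and the tertiary alcohol acetylated.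
3. Enabling feature: in the 14-membered ring the methyl carbinol C12 is joined through C13–C14 to the sp2 carbon C1 of the C1(=C15)–C2(=O) enone, so C12–C13–C14–C1 is a hydrogenated (E)-dienyl carbinol and C13 can arrive as the terminus of an ethynyl group on C1. C12 is the only methyl ketone of the chain, and its 1,4-partner C9 lets both carbonyls travel as one 2-methylfuran until two steps before ring closure.
4. Open chain: C1–C2 by Nozaki–Hiyama–Kishi coupling of an epoxy aldehyde with an enynyl triflate; C3/C4 by Sharpless epoxidation; C5–C6 by copper-catalysed Grignard–allyl bromide coupling; C8 by organocatalytic conjugate addition of 2-methylfuran to crotonaldehyde.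
5. Rings in order: furan (bought, opened in step 14), oxirane (step 7), 14-membered carbocycle (step 16).

Key step: step 16

Remark (assumption): the (2R,5R) antipode of the imidazolidinone (step 3) is taken to give the S aldehyde, and the chosen antipode of the bis(sulfonamide)diol ligand (step 16) to give Re-face attack at C12; should either sense of induction be the reverse, the mirror-image catalyst is used.

**Route**

Step 1
Reactants: 1 3-methylbut-2-en-1-yl acetate (prenyl acetate)
Product: 2 (E)-4-hydroxy-3-methylbut-2-en-1-yl acetate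
Conditions: SeO2 (0.3 equiv), t-BuOOH, CH2Cl2, 0 °C → rt
Reagents that add atoms: tert-butyl hydroperoxide, CC(C)(C)OO; selenium dioxide (oxygen relay), O=[Se]=O
Why: Selenium dioxide allylic oxidation (ene reaction, then [2,3]-sigmatropic shift) hydroxylates the methyl group trans to the chain of a trisubstituted alkene, so the (E)-allylic alcohol should form.

Step 2
Reactants: 2 (E)-4-hydroxy-3-methylbut-2-en-1-yl acetate
Product: 3 (E)-4-bromo-3-methylbut-2-en-1-yl acetate
Conditions: CBr4, PPh3, CH2Cl2, 0 °C
Reagents that add atoms: carbon tetrabromide, BrC(Br)(Br)Br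
Why: The Appel reaction replaces the primary allylic hydroxyl by bromide through SN2 displacement of the oxyphosphonium ion, leaving the alkene geometry and the acetate untouched.

Step 3
Reactants: 4 2-methylfuran; 5 (E)-but-2-enal (crotonaldehyde)
Product: 7 (S)-3-(5-methylfuran-2-yl)butan-1-ol, via (S)-3-(5-methylfuran-2-yl)butanal 6 (not isolated)
Conditions: (2R,5R)-5-benzyl-2-tert-butyl-3-methylimidazolidin-4-one·CF3CO2H (20 mol%), CHCl3, −40 °C; then NaBH4, EtOH, 0 °C
Reagents that add atoms: none
Why: In this iminium-catalysed Friedel–Crafts conjugate addition (known for 2-methylfuran with crotonaldehyde) the imidazolidinone shields one face of the enal β-carbon, so attack by the furan C5 position sets C8 as S, and in situ borohydride reduction turns the sensitive aldehyde into the stable alcohol.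

Step 4
Reactants: 7 (S)-3-(5-methylfuran-2-yl)butan-1-ol
Product: 8 (S)-2-(4-bromobutan-2-yl)-5-methylfuran
Conditions: CBr4, PPh3, CH2Cl2, 0 °C
Reagents that add atoms: carbon tetrabromide, BrC(Br)(Br)Br
Why: The Appel reaction works under neutral conditions, so the acid-sensitive furan and the remote C8 stereocentre are not disturbed.

Step 5
Reactants: 8 (S)-2-(4-bromobutan-2-yl)-5-methylfuran; 3 (E)-4-bromo-3-methylbut-2-en-1-yl acetate
Product: 10 (2E,7S)-3-methyl-7-(5-methylfuran-2-yl)oct-2-en-1-yl acetate, via Grignard reagent 9 (not isolated)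
Conditions: Mg, THF, 40 °C; then added to 3, Li2CuCl4 (3 mol%), THF, −78 → −20 °C
Reagents that add atoms: none
Why: Copper-catalysed cross-coupling of a primary alkyl Grignard reagent with a primary allylic bromide is an SN2 displacement at the CH2Br carbon that is faster than attack on the allylic acetate, so C6 is joined to C5 with the (E)-trisubstituted alkene intact.

Step 6
Reactants: 10 (2E,7S)-3-methyl-7-(5-methylfuran-2-yl)oct-2-en-1-yl acetate
Product: 11 (2E,7S)-3-methyl-7-(5-methylfuran-2-yl)oct-2-en-1-ol
Conditions: K2CO3 (cat.), MeOH, rt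
Reagents that add atoms: none
Why: Base-catalysed transesterification with methanol frees the allylic alcohol that must direct the epoxidation.

Step 7
Reactants: 11 (2E,7S)-3-methyl-7-(5-methylfuran-2-yl)oct-2-en-1-ol
Product: 12 [(2S,3S)-3-methyl-3-[(4S)-4-(5-methylfuran-2-yl)pentyl]oxiran-2-yl]methanol
Conditions: Ti(OiPr)4 (10 mol%), L-(+)-diethyl tartrate (12 mol%), t-BuOOH, 4 Å MS, CH2Cl2, −20 °C
Reagents that add atoms: tert-butyl hydroperoxide, CC(C)(C)OO
Why: Sharpless asymmetric epoxidation of the (E)-trisubstituted allylic alcohol delivers oxygen to the face fixed by the L-(+)-tartrate–titanium complex, which sets C3 and C4 as the trans (2S,3S) epoxy alcohol, and the bound hydroxyl makes this alkene react far faster than the remote furan.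

Step 8
Reactants: 12 [(2S,3S)-3-methyl-3-[(4S)-4-(5-methylfuran-2-yl)pentyl]oxiran-2-yl]methanol
Product: 13 (2R,3S)-3-methyl-3-[(4S)-4-(5-methylfuran-2-yl)pentyl]oxirane-2-carbaldehyde
Conditions: Dess–Martin periodinane, CH2Cl2, 0 °C → rt
Reagents that add atoms: none
Why: Dess–Martin oxidation converts the primary epoxy alcohol into the epoxy aldehyde under near-neutral conditions that spare epoxide and furan (no stereocentre changes; only the descriptor of the aldehyde-bearing carbon does).

Step 9
Reactants: 14 2-methylpropanoyl chloride; 15 bis(trimethylsilyl)acetylene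
Product: 16 4-methyl-1-(trimethylsilyl)pent-1-yn-3-one
Conditions: AlCl3, CH2Cl2, 0 °C
Reagents that add atoms: none
Why: Friedel–Crafts-type acylation of the alkynylsilane (ipso substitution of one silyl group by the acylium ion) is the standard route to silyl ynones.

Step 10
Reactants: 16 4-methyl-1-(trimethylsilyl)pent-1-yn-3-one
Product: 17 4-methyl-1-(trimethylsilyl)pent-3-en-1-yn-3-yl trifluoromethanesulfonate
Conditions: Tf2O, 2,6-di-tert-butyl-4-methylpyridine, CH2Cl2, 0 °C → rt
Reagents that add atoms: trifluoromethanesulfonic anhydride, O=S(=O)(OS(=O)(=O)C(F)(F)F)C(F)(F)F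
Why: O-Sulfonylation of the ketone followed by loss of its only α-proton (the isopropyl methine) is the known hindered-base route from ketones to vinyl triflates and here can only give the tetrasubstituted enynyl triflate.

Step 11
Reactants: 13 (2R,3S)-3-methyl-3-[(4S)-4-(5-methylfuran-2-yl)pentyl]oxirane-2-carbaldehyde; 17 4-methyl-1-(trimethylsilyl)pent-3-en-1-yn-3-yl trifluoromethanesulfonate
Product: 18 1-[(2S,3S)-3-methyl-3-[(4S)-4-(5-methylfuran-2-yl)pentyl]oxiran-2-yl]-2-(propan-2-ylidene)-4-(trimethylsilyl)but-3-yn-1-ol (both carbinol epimers)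
Conditions: CrCl2 (4 equiv), NiCl2 (2 mol%), DMF, rt
Reagents that add atoms: none
Why: In the Nozaki–Hiyama–Kishi reaction zerovalent nickel inserts into the C–OTf bond, the alkenyl group passes to trivalent chromium and adds only to the aldehyde, which forms C1–C2 without opening the epoxide; the new carbinol centre is irrelevant because it is oxidised next.

Step 12
Reactants: 18 1-[(2S,3S)-3-methyl-3-[(4S)-4-(5-methylfuran-2-yl)pentyl]oxiran-2-yl]-2-(propan-2-ylidene)-4-(trimethylsilyl)but-3-yn-1-ol
Product: 19 1-[(2R,3S)-3-methyl-3-[(4S)-4-(5-methylfuran-2-yl)pentyl]oxiran-2-yl]-2-(propan-2-ylidene)-4-(trimethylsilyl)but-3-yn-1-one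
Conditions: Dess–Martin periodinane, CH2Cl2, 0 °C → rt
Reagents that add atoms: none
Why: Dess–Martin oxidation of the allylic, α-epoxy secondary alcohol gives the cross-conjugated epoxy enynone and erases the C2 carbinol centre.

Step 13
Reactants: 19 1-[(2R,3S)-3-methyl-3-[(4S)-4-(5-methylfuran-2-yl)pentyl]oxiran-2-yl]-2-(propan-2-ylidene)-4-(trimethylsilyl)but-3-yn-1-one
Product: 20 1-[(2R,3S)-3-methyl-3-[(4S)-4-(5-methylfuran-2-yl)pentyl]oxiran-2-yl]-2-(propan-2-ylidene)but-3-yn-1-one
Conditions: K2CO3 (0.2 equiv), MeOH, 0 °C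
Reagents that add atoms: none
Why: Methanolysis of the alkynyl C–Si bond frees the terminal alkyne while C8 is still flanked by the furan and so cannot epimerise.

Step 14
Reactants: 20 1-[(2R,3S)-3-methyl-3-[(4S)-4-(5-methylfuran-2-yl)pentyl]oxiran-2-yl]-2-(propan-2-ylidene)but-3-yn-1-one
Product: 21 1-[(2R,3S)-3-methyl-3-[(4S,6Z)-4-methyl-5,8-dioxonon-6-en-1-yl]oxiran-2-yl]-2-(propan-2-ylidene)but-3-yn-1-one
Conditions: mCPBA (1.0 equiv), CH2Cl2, −10 °C
Reagents that add atoms: 3-chloroperoxybenzoic acid, OOC(=O)c1cccc(Cl)c1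
Why: Peracid oxidation of a 2,5-dialkylfuran (epoxidation of the furan, then ring opening) is the classical unmasking to the (Z)-ene-1,4-dione, and the electron-rich furan should react well before the electron-poor tetrasubstituted enone or the alkyne.

Step 15
Reactants: 21 1-[(2R,3S)-3-methyl-3-[(4S,6Z)-4-methyl-5,8-dioxonon-6-en-1-yl]oxiran-2-yl]-2-(propan-2-ylidene)but-3-yn-1-one
Product: 22 1-[(2R,3S)-3-methyl-3-[(4S)-4-methyl-5,8-dioxononyl]oxiran-2-yl]-2-(propan-2-ylidene)but-3-yn-1-one
Conditions: Hantzsch ester (diethyl 2,6-dimethyl-1,4-dihydropyridine-3,5-dicarboxylate, 1.2 equiv), toluene, 60 °C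
Reagents that add atoms: none
Why: Hydride transfer from the Hantzsch ester (conjugate reduction) should reduce only the doubly activated C10=C11 bond of the enedione and leave the singly activated tetrasubstituted C1=C15 enone, the epoxy ketone and the alkyne, giving the 1,4-diketone whose C12 methyl ketone is the electrophile of the key step.

Step 16
Reactants: 22 1-[(2R,3S)-3-methyl-3-[(4S)-4-methyl-5,8-dioxononyl]oxiran-2-yl]-2-(propan-2-ylidene)but-3-yn-1-one
Product: 25 (3R,4S,8S,12S,13E)-12-hydroxy-3,4-epoxycembra-1(15),13-diene-2,9-dione, via dienylborane 23 (not isolated), via dienyl(methyl)zinc reagent 24 (not isolated)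
Conditions: Cy2BH (1.05 equiv), toluene, 0 °C; Me2Zn (2.2 equiv), −78 °C; syringe-pump addition (12 h) into Ti(OiPr)4 (1.2 equiv) and the bis(sulfonamide)diol ligand from trans-cyclohexane-1,2-diamine and camphorsulfonic acid (20 mol%), toluene, rt, 2 mM; aq. NH4Cl
Reagents that add atoms: none
Why: Proposed new method: syn-hydroboration of the terminal enyne gives (E)-dienylborane 23, boron-to-zinc exchange with Me2Zn gives dienyl(methyl)zinc 24, and the titanium bis(sulfonamide)diolate formed from Ti(OiPr)4 and the ligand activates the C12 methyl ketone and transfers the dienyl group to it, which forms C12–C13 and closes the 14-membered carbocycle in a 14-exo-trig addition. The closest known reactions are the enantioselective macrocyclisation of ω-alkynals by the same hydroboration/boron–zinc exchange sequence under amino alcohol catalysis and the intermolecular titanium-catalysed enantioselective vinylation and dienylation of methyl ketones with alkenylzinc reagents made from alkynes and enynes; the step merges the two. C12 is the only new stereocentre and is set by the chiral titanium complex, which should deliver the dienyl group to the Re face of the ketone (12S in 25, 12R once C13=C14 is saturated), the remote C3, C4 and C8 centres having little say. Chemoselectivity is needed twice: the borane must add to the alkyne and not reduce a ketone, which the much faster hydroboration of terminal alkynes by Cy2BH secures, and the dienylzinc must pick C12, which is the only unhindered methyl ketone, whereas attack at C9 would need an 11-membered ring at an α-branched ketone and attack at C2 a 4-membered ring. Intermolecular addition is held back by the slow addition into the catalyst solution, since the dienylzinc does not add to ketones at a useful rate without the titanium Lewis acid.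

Step 17
Reactants: 25 (3R,4S,8S,12S,13E)-12-hydroxy-3,4-epoxycembra-1(15),13-diene-2,9-dione
Product: 26 (3R,4S,8S,12R)-12-hydroxy-3,4-epoxycembr-1(15)-ene-2,9-dione
Conditions: H2 (1–3 atm), RhCl(PPh3)3 (5 mol%), benzene, rt
Reagents that add atoms: none
Why: Homogeneous rhodium-catalysed hydrogenation should reduce the 1,2-disubstituted C13=C14 bond and not the tetrasubstituted C1=C15 enone bond, the ketones or the epoxide; C12 is untouched (its descriptor changes from S to R only because C13 becomes sp3).

Step 18
Reactants: 26 (3R,4S,8S,12R)-12-hydroxy-3,4-epoxycembr-1(15)-ene-2,9-dione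
Product: 27 (3R,4S,8S,12R)-12-acetoxy-3,4-epoxycembr-1(15)-ene-2,9-dione (CNP0229580.1)
Conditions: Ac2O, DMAP, Et3N, CH2Cl2, rt → 40 °C
Reagents that add atoms: acetic anhydride, CC(=O)OC(C)=O
Why: DMAP-catalysed acylation (nucleophilic catalysis through the N-acetylpyridinium ion) is the standard esterification of tertiary alcohols and should give the target with all four stereocentres in place.

**Compound list**

1 | 3-methylbut-2-en-1-yl acetate | CC(C)=CCOC(C)=O | starting material
2 | (E)-4-hydroxy-3-methylbut-2-en-1-yl acetate | CC(=O)OC/C=C(\C)CO | intermediate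
3 | (E)-4-bromo-3-methylbut-2-en-1-yl acetate | CC(=O)OC/C=C(\C)CBr | intermediate
4 | 2-methylfuran | Cc1ccco1 | starting material
5 | (E)-but-2-enal | C/C=C/C=O | starting material
6 | (S)-3-(5-methylfuran-2-yl)butanal | Cc1ccc(o1)[C@@H](C)CC=O | intermediate
7 | (S)-3-(5-methylfuran-2-yl)butan-1-ol | Cc1ccc(o1)[C@@H](C)CCO | intermediate
8 | (S)-2-(4-bromobutan-2-yl)-5-methylfuran | Cc1ccc(o1)[C@@H](C)CCBr | intermediate
9 | [(3S)-3-(5-methylfuran-2-yl)butyl]magnesium bromide | Cc1ccc(o1)[C@@H](C)CC[Mg]Br | intermediate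
10 | (2E,7S)-3-methyl-7-(5-methylfuran-2-yl)oct-2-en-1-yl acetate | Cc1ccc(o1)[C@@H](C)CCC/C(C)=C/COC(C)=O | intermediate
11 | (2E,7S)-3-methyl-7-(5-methylfuran-2-yl)oct-2-en-1-ol | Cc1ccc(o1)[C@@H](C)CCC/C(C)=C/CO | intermediate
12 | [(2S,3S)-3-methyl-3-[(4S)-4-(5-methylfuran-2-yl)pentyl]oxiran-2-yl]methanol | Cc1ccc(o1)[C@@H](C)CCC[C@]2(C)O[C@H]2CO | intermediate
13 | (2R,3S)-3-methyl-3-[(4S)-4-(5-methylfuran-2-yl)pentyl]oxirane-2-carbaldehyde | Cc1ccc(o1)[C@@H](C)CCC[C@]2(C)O[C@H]2C=O | intermediate
14 | 2-methylpropanoyl chloride | CC(C)C(Cl)=O | starting material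
15 | bis(trimethylsilyl)acetylene | C[Si](C)(C)C#C[Si](C)(C)C | starting material
16 | 4-methyl-1-(trimethylsilyl)pent-1-yn-3-one | CC(C)C(=O)C#C[Si](C)(C)C | intermediate
17 | 4-methyl-1-(trimethylsilyl)pent-3-en-1-yn-3-yl trifluoromethanesulfonate | CC(C)=C(OS(=O)(=O)C(F)(F)F)C#C[Si](C)(C)C | intermediate
18 | 1-[(2S,3S)-3-methyl-3-[(4S)-4-(5-methylfuran-2-yl)pentyl]oxiran-2-yl]-2-(propan-2-ylidene)-4-(trimethylsilyl)but-3-yn-1-ol (both carbinol epimers) | Cc1ccc(o1)[C@@H](C)CCC[C@]2(C)O[C@H]2C(O)C(=C(C)C)C#C[Si](C)(C)C | intermediate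
19 | 1-[(2R,3S)-3-methyl-3-[(4S)-4-(5-methylfuran-2-yl)pentyl]oxiran-2-yl]-2-(propan-2-ylidene)-4-(trimethylsilyl)but-3-yn-1-one | Cc1ccc(o1)[C@@H](C)CCC[C@]2(C)O[C@H]2C(=O)C(=C(C)C)C#C[Si](C)(C)C | intermediate
20 | 1-[(2R,3S)-3-methyl-3-[(4S)-4-(5-methylfuran-2-yl)pentyl]oxiran-2-yl]-2-(propan-2-ylidene)but-3-yn-1-one | Cc1ccc(o1)[C@@H](C)CCC[C@]2(C)O[C@H]2C(=O)C(=C(C)C)C#C | intermediate
21 | 1-[(2R,3S)-3-methyl-3-[(4S,6Z)-4-methyl-5,8-dioxonon-6-en-1-yl]oxiran-2-yl]-2-(propan-2-ylidene)but-3-yn-1-one | CC(=O)/C=C\C(=O)[C@@H](C)CCC[C@]1(C)O[C@H]1C(=O)C(=C(C)C)C#C | intermediate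
22 | 1-[(2R,3S)-3-methyl-3-[(4S)-4-methyl-5,8-dioxononyl]oxiran-2-yl]-2-(propan-2-ylidene)but-3-yn-1-one | CC(=O)CCC(=O)[C@@H](C)CCC[C@]1(C)O[C@H]1C(=O)C(=C(C)C)C#C | intermediate
23 | dicyclohexyl[(1E)-4-methyl-3-{[(2R,3S)-3-methyl-3-[(4S)-4-methyl-5,8-dioxononyl]oxiran-2-yl]carbonyl}penta-1,3-dien-1-yl]borane | CC(=O)CCC(=O)[C@@H](C)CCC[C@]1(C)O[C@H]1C(=O)C(=C(C)C)/C=C/B(C2CCCCC2)C3CCCCC3 | intermediate
24 | methyl[(1E)-4-methyl-3-{[(2R,3S)-3-methyl-3-[(4S)-4-methyl-5,8-dioxononyl]oxiran-2-yl]carbonyl}penta-1,3-dien-1-yl]zinc | CC(=O)CCC(=O)[C@@H](C)CCC[C@]1(C)O[C@H]1C(=O)C(=C(C)C)/C=C/[Zn]C | intermediate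
25 | (3R,4S,8S,12S,13E)-12-hydroxy-3,4-epoxycembra-1(15),13-diene-2,9-dione | C1C(=O)[C@@H](C)CCC[C@]2(C)O[C@H]2C(=O)C(=C(C)C)/C=C/[C@@](C)(O)C1 | intermediate
26 | (3R,4S,8S,12R)-12-hydroxy-3,4-epoxycembr-1(15)-ene-2,9-dione | O[C@@]1(C)CCC(=O)[C@@H](C)CCC[C@]2(C)O[C@H]2C(=O)C(=C(C)C)CC1 | intermediate
27 | (3R,4S,8S,12R)-12-acetoxy-3,4-epoxycembr-1(15)-ene-2,9-dione (CNP0229580.1) | CC(=O)O[C@@]1(C)CCC(=O)[C@@H](C)CCC[C@]2(C)O[C@H]2C(=O)C(=C(C)C)CC1 | target

**Step count and weak points**

Total steps: 18. Longest linear sequence: 14 steps (steps 3–8 and 11–18, from 2-methylfuran and crotonaldehyde); steps 1–2 and 9–10 are side branches.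

Steps most likely to fail:

1. Step 16 (bears the label "Proposed new method"). What may go wrong:
 - borane reduction of the methyl ketone competing with alkyne hydroboration;
 - slow catalytic turnover at high dilution, so that the dienylzinc is lost to protonolysis or to intermolecular addition;
 - poor facial discrimination between the methyl and the methylene substituent of the C12 ketone, giving both C12 epimers.

 Fallback (known chemistry; it sets out from 12 and comes back at 25, making C12–C13 between two molecules and closing the ring at C1–C2). mCPBA opens the furan of 12 to the (Z)-enedione epoxy alcohol F1, and H2 over Pd/C saturates it to the diketone epoxy alcohol F2. Compound 17 is desilylated (K2CO3, MeOH, 0 °C) to the enynyl triflate F3. F3 is hydrozirconated with Cp2Zr(H)Cl, transmetalated with Me2Zn and added to the methyl ketone of F2 under Ti(OiPr)4 and the same ligand; this is the established intermolecular dienylation of methyl ketones, with the primary hydroxyl carried as its zinc alkoxide, and it gives the tertiary dienol triflate F4. Dess–Martin periodinane oxidises only the primary alcohol to the hydroxy aldehyde F5. CrCl2 with catalytic NiCl2 in DMF at high dilution closes C1–C2 by intramolecular Nozaki–Hiyama–Kishi reaction to the macrocyclic diol F6, and Dess–Martin oxidation of the C2 carbinol gives 25.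

2. Step 11. What may go wrong:
 - sluggish insertion and alkenyl transfer with the tetrasubstituted enynyl triflate;
 - allenyl-type transposition of the alkenylmetal (attack through the alkyne terminus);
 - Lewis-acid or chloride opening of the epoxy aldehyde during a long reaction.

 Fallback (it sets out from 13 and comes back at 18; the fragment and the bond-forming principle both change). 1,1-Dibromo-2-methylprop-1-ene and ethynyltrimethylsilane are joined by Sonogashira monocoupling [PdCl2(PPh3)2, CuI, i-Pr2NH] to the bromoenyne F7. Bromine–lithium exchange (t-BuLi, Et2O, −78 °C) gives the alkenyllithium F8, which adds to 13 at −78 °C to give 18.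

3. Step 17. What may go wrong:
 - stalling at the hindered trans-alkene next to the quaternary carbinol, possibly aggravated by transannular hemiketal formation between the C12 hydroxyl and the C9 ketone;
 - migration or reduction of the C1=C15 double bond;
 - reductive opening of the epoxy ketone on forcing.

 Fallback (it sets out from 25 and comes back at 27; the order of the last two operations and the reduction principle both change). 25 is acetylated first (Ac2O, DMAP, Et3N) to the dienyl acetate F9. C13=C14 is then reduced with diimide generated from 2-nitrobenzenesulfonohydrazide and Et3N (CH2Cl2, rt), a metal-free concerted hydrogen transfer that leaves tetrasubstituted and carbonyl-conjugated double bonds, ketones and epoxides alone and gives 27 directly.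

Further compounds
F1 | step 16 | (3Z,6S)-9-[(2S,3S)-3-(hydroxymethyl)-2-methyloxiran-2-yl]-6-methylnon-3-ene-2,5-dione | CC(=O)/C=C\C(=O)[C@@H](C)CCC[C@]1(C)O[C@H]1CO
F2 | step 16 | (6S)-9-[(2S,3S)-3-(hydroxymethyl)-2-methyloxiran-2-yl]-6-methylnonane-2,5-dione | CC(=O)CCC(=O)[C@@H](C)CCC[C@]1(C)O[C@H]1CO
F3 | step 16 | 4-methylpent-3-en-1-yn-3-yl trifluoromethanesulfonate | CC(C)=C(OS(=O)(=O)C(F)(F)F)C#C
F4 | step 16 | (4E,6S,10S)-6-hydroxy-13-[(2S,3S)-3-(hydroxymethyl)-2-methyloxiran-2-yl]-2,6,10-trimethyl-9-oxotrideca-2,4-dien-3-yl trifluoromethanesulfonate | CC(C)=C(OS(=O)(=O)C(F)(F)F)/C=C/[C@@](C)(O)CCC(=O)[C@@H](C)CCC[C@]1(C)O[C@H]1CO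
F5 | step 16 | (4E,6S,10S)-13-[(2S,3R)-3-formyl-2-methyloxiran-2-yl]-6-hydroxy-2,6,10-trimethyl-9-oxotrideca-2,4-dien-3-yl trifluoromethanesulfonate | CC(C)=C(OS(=O)(=O)C(F)(F)F)/C=C/[C@@](C)(O)CCC(=O)[C@@H](C)CCC[C@]1(C)O[C@H]1C=O
F6 | step 16 | (3S,4S,8S,12S,13E)-2,12-dihydroxy-3,4-epoxycembra-1(15),13-dien-9-one (both C2 epimers) | C1C(=O)[C@@H](C)CCC[C@]2(C)O[C@H]2C(O)C(=C(C)C)/C=C/[C@@](C)(O)C1
F7 | step 11 | (3-bromo-4-methylpent-3-en-1-yn-1-yl)trimethylsilane | CC(C)=C(Br)C#C[Si](C)(C)C
F8 | step 11 | [4-methyl-1-(trimethylsilyl)pent-3-en-1-yn-3-yl]lithium | CC(C)=C([Li])C#C[Si](C)(C)C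
F9 | step 17 | (3R,4S,8S,12S,13E)-12-acetoxy-3,4-epoxycembra-1(15),13-diene-2,9-dione | C1C(=O)[C@@H](C)CCC[C@]2(C)O[C@H]2C(=O)C(=C(C)C)/C=C/[C@@](C)(OC(C)=O)C1
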